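Ring B is disconnected at C1'–C2' and C5'–C6'. The feature used is that C6' (carbinol) and C4' (C–Cl) are 1,3-related through C5', an aldol pattern, while C1' is a CH between C6' and the quaternary C6 of ring A. One amine-catalysed operation joins the ring A acetaldehyde 5 (C1' = CH2, C6' = CHO) to butenone by Michael addition and aldol condensation, closing ring B as cyclohex-2-enone 9 and setting C1'. Precursor 5 is the (3R,6S)-3-bromo-oxane with CH2CHO on C6; it comes from (S)-linalool, whose carbinol carbon is C6 and whose vinyl group is C1'–C6'. Enone 9 then delivers the C6' oxygen, the C4' methyl and both halogens.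

Key step: step 4

Locants: ring A = O1, C2 (CMe2), C3 (CHBr), C4, C5, C6 (CMe); ring B = C1' (on C6), C2', C3' (CHBr), C4' (CMeCl), C5', C6' (CHOH). "Lower face" of ring B is the face that carries ring A at C1'; "upper face" is the other one. Target configuration: 3R,6S,1'R,3'S,4'S,6'S.
Assumption: (S)-(+)-linalool is bought in high enantiomeric purity; its carbinol centre becomes C6 without change.

Step 1
Reactants: 1 (S)-linalool
Product: 2 (3R,6S)-3-bromo-6-ethenyl-2,2,6-trimethyloxane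
Conditions: TBCO, MeNO2, 0 °C to rt, dark
Reagents that add atoms: 2,4,4,6-tetrabromocyclohexa-2,5-dien-1-one (TBCO), O=C1C(Br)=CC(Br)(Br)C=C1Br
Why: Electrophilic bromoetherification: the tertiary hydroxyl opens the bromonium ion of the trisubstituted alkene at its tertiary carbon (C2) in a 6-endo chair closure that puts Br equatorial; C3 forms without useful bias from C6 (CH3 and vinyl are alike in size), so the (3R) epimer 2 is taken by chromatography and the (3S) epimer can be returned to 1 by zinc-mediated reductive ring opening.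

Step 2
Reactants: 2 (3R,6S)-3-bromo-6-ethenyl-2,2,6-trimethyloxane
Product: 4 2-[(2S,5R)-5-bromo-2,6,6-trimethyloxan-2-yl]ethan-1-ol, via B-alkyl-9-BBN adduct 3 (not isolated)
Conditions: 9-BBN, THF, 50 °C; then NaOH, H2O2, 0 °C to rt
Reagents that add atoms: hydrogen peroxide, OO
Why: Hydroboration–oxidation: the hindered borane places boron on the terminal vinyl carbon and alkaline peroxide replaces boron by OH; no stereocentre is touched and the equatorial, neopentyl-type C3 bromide is inert to both reagents.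

Step 3
Reactants: 4 2-[(2S,5R)-5-bromo-2,6,6-trimethyloxan-2-yl]ethan-1-ol
Product: 5 2-[(2S,5R)-5-bromo-2,6,6-trimethyloxan-2-yl]acetaldehyde
Conditions: DMP, NaHCO3, CH2Cl2, 0 °C to rt
Reagents that add atoms: none
Why: Periodinane oxidation (DMP = 1,1,1-triacetoxy-1,1-dihydro-1,2-benziodoxol-3(1H)-one) of the primary alcohol stops at the aldehyde under buffered conditions, so the β-alkoxy aldehyde should neither over-oxidise nor eliminate.

Step 4
Reactants: 5 2-[(2S,5R)-5-bromo-2,6,6-trimethyloxan-2-yl]acetaldehyde; 6 but-3-en-2-one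
Product: 9 (4R)-4-[(2S,5R)-5-bromo-2,6,6-trimethyloxan-2-yl]cyclohex-2-en-1-one, via keto aldehyde 7 (not isolated), via ketol 8 (not isolated)
Conditions: (S)-α,α-diphenylprolinol trimethylsilyl ether (20 mol%), ethyl 3,4-dihydroxybenzoate (20 mol%), neat, 4 °C; then LiOH·H2O (cat.), i-PrOH, rt
Reagents that add atoms: none
Why: The (S)-pyrrolidine forms the E-enamine of 5, whose C1' adds to the terminus of 6 from the face opposite the diphenyl(silyloxy)methyl group (C1'–C2' bond), and hydrolysis returns the catalyst and gives keto aldehyde 7 with C1' set (S in 7, R in 9); the closest known reaction is the amine-catalysed Michael addition of aldehydes to vinyl ketones. LiOH then enolises the methyl ketone toward C5', which attacks the C6' aldehyde in a 6-(enolendo)-exo-trig aldol closure of ring B (ketol 8), and E1cB loss of water gives enone 9, a Robinson-type annulation overall. C1' is controlled by the catalyst, which should override the weak bias of quaternary C6, whose CH3 and C5 arms are alike in size. The step needs C1' to be the only nucleophilic carbon of 5 and needs ring A to survive: 5 is β-quaternary and so cannot self-condense readily, and its β-oxygen O1 is a tertiary ring alkoxide, a poor leaving group for retro-oxa-Michael cleavage in the weakly acidic amine stage. In the base stage the aldehyde is consumed by the fast intramolecular aldol before C1' can enolise, and the equatorial C3 bromide has no antiperiplanar hydrogen for elimination.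

Step 5
Reactants: 9 (4R)-4-[(2S,5R)-5-bromo-2,6,6-trimethyloxan-2-yl]cyclohex-2-en-1-one
Product: 10 (1S,5R,6S)-5-[(2S,5R)-5-bromo-2,6,6-trimethyloxan-2-yl]-7-oxabicyclo[4.1.0]heptan-2-one
Conditions: H2O2 (30% aq), NaOH (cat.), MeOH, 0 °C
Reagents that add atoms: hydrogen peroxide, OO
Why: Weitz–Scheffer nucleophilic epoxidation: hydroperoxide adds to C6' anti to the bulky pseudo-equatorial ring A substituent on C1' and the enolate closes the oxirane, so C5' and C6' are set with the oxygen on the upper face.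

Step 6
Reactants: 10 (1S,5R,6S)-5-[(2S,5R)-5-bromo-2,6,6-trimethyloxan-2-yl]-7-oxabicyclo[4.1.0]heptan-2-one
Product: 12 (1S,5R,6S)-5-[(2S,5R)-5-bromo-2,6,6-trimethyloxan-2-yl]-7-oxabicyclo[4.1.0]hept-2-en-2-yl trifluoromethanesulfonate, via potassium enolate 11 (not isolated)
Conditions: KN(SiMe3)2, THF, −78 °C; then PhNTf2
Reagents that add atoms: N-phenylbis(trifluoromethanesulfonimide) (PhNTf2), FC(F)(F)S(=O)(=O)N(c1ccccc1)S(=O)(=O)C(F)(F)F
Why: Kinetic deprotonation at C3', the only enolisable α-carbon (C5' is an oxirane CH), followed by O-triflation of the enolate gives the C3'=C4' enol triflate; no stereocentre changes.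

Step 7
Reactants: 12 (1S,5R,6S)-5-[(2S,5R)-5-bromo-2,6,6-trimethyloxan-2-yl]-7-oxabicyclo[4.1.0]hept-2-en-2-yl trifluoromethanesulfonate
Product: 13 (1R,5R,6S)-5-[(2S,5R)-5-bromo-2,6,6-trimethyloxan-2-yl]-2-methyl-7-oxabicyclo[4.1.0]hept-2-ene
Conditions: MeZnCl, Pd(PPh3)4 (5 mol%), THF, 0 °C to rt
Reagents that add atoms: methylzinc chloride, C[Zn]Cl
Why: Negishi coupling: zerovalent palladium inserts into the C4'–OTf bond, zinc transfers methyl and reductive elimination forms C4'–CH3, which should outrun ionisation of the hindered alkenyl oxirane if the reaction is stopped at full conversion; the secondary alkyl bromide of ring A is inert to Pd(PPh3)4.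

Step 8
Reactants: 13 (1R,5R,6S)-5-[(2S,5R)-5-bromo-2,6,6-trimethyloxan-2-yl]-2-methyl-7-oxabicyclo[4.1.0]hept-2-ene
Product: 14 (1R,6R)-6-[(2S,5R)-5-bromo-2,6,6-trimethyloxan-2-yl]-3-methylcyclohex-3-en-1-ol
Conditions: HCO2H, Et3N, Pd2(dba)3·CHCl3 (cat.), n-Bu3P, THF, rt
Reagents that add atoms: none
Why: Palladium-catalysed formate hydrogenolysis of an alkenyl oxirane: zerovalent palladium ionises the allylic C5'–O bond, formate loses CO2 and hydride is delivered to C5', which leaves the C3'=C4' alkene in place and the C6' oxygen untouched (OH trans to ring A).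

Step 9
Reactants: 14 (1R,6R)-6-[(2S,5R)-5-bromo-2,6,6-trimethyloxan-2-yl]-3-methylcyclohex-3-en-1-ol
Product: 15 (6S)-6-[(2S,5R)-5-bromo-2,6,6-trimethyloxan-2-yl]-3-methylcyclohex-3-en-1-one
Conditions: DMP, NaHCO3, CH2Cl2, 0 °C
Reagents that add atoms: none
Why: Buffered periodinane oxidation gives the β,γ-unsaturated ketone without base, so the alkene should not move into conjugation and C1' should not epimerise; the crude ketone is reduced at once.

Step 10
Reactants: 15 (6S)-6-[(2S,5R)-5-bromo-2,6,6-trimethyloxan-2-yl]-3-methylcyclohex-3-en-1-one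
Product: 16 (1S,6R)-6-[(2S,5R)-5-bromo-2,6,6-trimethyloxan-2-yl]-3-methylcyclohex-3-en-1-ol
Conditions: LiBH(s-Bu)3, THF, −78 °C
Reagents that add atoms: none
Why: The bulky borohydride attacks the ketone along the equatorial trajectory from the upper face and gives the axial C6' alcohol cis to ring A (6'S), so the oxidation–reduction pair inverts C6'.

Step 11
Reactants: 16 (1S,6R)-6-[(2S,5R)-5-bromo-2,6,6-trimethyloxan-2-yl]-3-methylcyclohex-3-en-1-ol
Product: 17 tert-butyl{[(1S,6R)-6-[(2S,5R)-5-bromo-2,6,6-trimethyloxan-2-yl]-3-methylcyclohex-3-en-1-yl]oxy}dimethylsilane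
Conditions: TBSOTf, 2,6-lutidine, CH2Cl2, −78 to 0 °C
Reagents that add atoms: tert-butyldimethylsilyl trifluoromethanesulfonate (TBSOTf), CC(C)(C)[Si](C)(C)OS(=O)(=O)C(F)(F)F
Why: Silylation of the hindered axial alcohol with the silyl triflate; the ether shields the lower face of the C3'=C4' alkene and removes hydroxyl direction in step 12.

Step 12
Reactants: 17 tert-butyl{[(1S,6R)-6-[(2S,5R)-5-bromo-2,6,6-trimethyloxan-2-yl]-3-methylcyclohex-3-en-1-yl]oxy}dimethylsilane
Product: 18 tert-butyl{[(1S,3S,4R,6R)-4-[(2S,5R)-5-bromo-2,6,6-trimethyloxan-2-yl]-1-methyl-7-oxabicyclo[4.1.0]heptan-3-yl]oxy}dimethylsilane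
Conditions: mCPBA, NaHCO3, CH2Cl2, 0 °C
Reagents that add atoms: 3-chloroperoxybenzoic acid (mCPBA), OOC(=O)c1cccc(Cl)c1
Why: Prilezhaev epoxidation of the trisubstituted alkene from the upper face, anti to the pseudo-axial C6' silyloxy group, sets C3' and C4' with the oxirane oxygen up.

Step 13
Reactants: 18 tert-butyl{[(1S,3S,4R,6R)-4-[(2S,5R)-5-bromo-2,6,6-trimethyloxan-2-yl]-1-methyl-7-oxabicyclo[4.1.0]heptan-3-yl]oxy}dimethylsilane
Product: 19 (1R,2R,4S,5R)-2-bromo-5-[(2S,5R)-5-bromo-2,6,6-trimethyloxan-2-yl]-4-{[tert-butyl(dimethyl)silyl]oxy}-2-methylcyclohexan-1-ol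
Conditions: HBr (48% aq), CHCl3, −10 °C
Reagents that add atoms: hydrogen bromide, Br
Why: Acid-mediated trans-diaxial oxirane opening: bromide attacks the tertiary C4' from the lower face with inversion, the site favoured both by charge and by the chair-like transition state, giving axial C4'–Br and axial C3'–OH.

Step 14
Reactants: 19 (1R,2R,4S,5R)-2-bromo-5-[(2S,5R)-5-bromo-2,6,6-trimethyloxan-2-yl]-4-{[tert-butyl(dimethyl)silyl]oxy}-2-methylcyclohexan-1-ol
Product: 21 tert-butyl{[(1S,2R,4S,5S)-4-bromo-2-[(2S,5R)-5-bromo-2,6,6-trimethyloxan-2-yl]-5-chloro-5-methylcyclohexyl]oxy}dimethylsilane, via C3' triflate 20 (not isolated)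
Conditions: Tf2O, 2,6-lutidine, CH2Cl2, −78 °C; then n-Bu4NCl, −78 to 0 °C
Reagents that add atoms: tetrabutylammonium chloride, CCCC[N+](CCCC)(CCCC)CCCC.[Cl-]
Why: Neighbouring-group participation with 1,2-bromine shift: the antiperiplanar axial C4' bromine displaces the C3' triflate with inversion to give the lower-face bromonium ion, and chloride should open it from the upper face at C4', the tertiary carbon that carries most of the positive charge, so that Br ends on C3' and Cl on C4', trans and both equatorial (3'S,4'S).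

Step 15
Reactants: 21 tert-butyl{[(1S,2R,4S,5S)-4-bromo-2-[(2S,5R)-5-bromo-2,6,6-trimethyloxan-2-yl]-5-chloro-5-methylcyclohexyl]oxy}dimethylsilane
Product: 22 (1S,2R,4S,5S)-4-bromo-2-[(2S,5R)-5-bromo-2,6,6-trimethyloxan-2-yl]-5-chloro-5-methylcyclohexan-1-ol
Conditions: HF·pyridine, THF, 0 °C to rt
Reagents that add atoms: none
Why: Fluoride-driven Si–O cleavage under acidic, non-basic conditions frees the C6' hydroxyl without exposing the vicinal bromochloride to elimination.

Compound list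
1 | (S)-linalool, (3S)-3,7-dimethylocta-1,6-dien-3-ol | O[C@](C)(C=C)CCC=C(C)C | starting material
2 | (3R,6S)-3-bromo-6-ethenyl-2,2,6-trimethyloxane (Br cis to the C6 methyl) | CC1(C)O[C@](C)(C=C)CC[C@H]1Br | intermediate
3 | B-alkyl-9-BBN adduct, 9-{2-[(2R,5R)-5-bromo-2,6,6-trimethyloxan-2-yl]ethyl}-9-borabicyclo[3.3.1]nonane | CC1(C)O[C@](C)(CCB2C3CCCC2CCC3)CC[C@H]1Br | intermediate
4 | 2-[(2S,5R)-5-bromo-2,6,6-trimethyloxan-2-yl]ethan-1-ol | CC1(C)O[C@](C)(CCO)CC[C@H]1Br | intermediate
5 | 2-[(2S,5R)-5-bromo-2,6,6-trimethyloxan-2-yl]acetaldehyde (ring A acetaldehyde) | CC1(C)O[C@](C)(CC=O)CC[C@H]1Br | intermediate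
6 | but-3-en-2-one | CC(=O)C=C | starting material
7 | keto aldehyde, (2S)-2-[(2S,5R)-5-bromo-2,6,6-trimethyloxan-2-yl]-5-oxohexanal | CC1(C)O[C@](C)([C@@H](C=O)CCC(C)=O)CC[C@H]1Br | intermediate
8 | ketol, (4R)-4-[(2S,5R)-5-bromo-2,6,6-trimethyloxan-2-yl]-3-hydroxycyclohexan-1-one (both C6' epimers) | CC1(C)O[C@](C)([C@@H]2CCC(=O)CC2O)CC[C@H]1Br | intermediate
9 | (4R)-4-[(2S,5R)-5-bromo-2,6,6-trimethyloxan-2-yl]cyclohex-2-en-1-one | CC1(C)O[C@](C)([C@@H]2CCC(=O)C=C2)CC[C@H]1Br | intermediate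
10 | (1S,5R,6S)-5-[(2S,5R)-5-bromo-2,6,6-trimethyloxan-2-yl]-7-oxabicyclo[4.1.0]heptan-2-one (5',6'-oxirane trans to ring A) | CC1(C)O[C@](C)([C@@H]2CCC(=O)[C@H]3O[C@@H]23)CC[C@H]1Br | intermediate
11 | potassium enolate, potassium (1S,5R,6S)-5-[(2S,5R)-5-bromo-2,6,6-trimethyloxan-2-yl]-7-oxabicyclo[4.1.0]hept-2-en-2-olate | CC1(C)O[C@](C)([C@@H]2CC=C([O-])[C@H]3O[C@@H]23)CC[C@H]1Br.[K+] | intermediate
12 | (1S,5R,6S)-5-[(2S,5R)-5-bromo-2,6,6-trimethyloxan-2-yl]-7-oxabicyclo[4.1.0]hept-2-en-2-yl trifluoromethanesulfonate | CC1(C)O[C@](C)([C@@H]2CC=C(OS(=O)(=O)C(F)(F)F)[C@H]3O[C@@H]23)CC[C@H]1Br | intermediate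
13 | (1R,5R,6S)-5-[(2S,5R)-5-bromo-2,6,6-trimethyloxan-2-yl]-2-methyl-7-oxabicyclo[4.1.0]hept-2-ene | CC1(C)O[C@](C)([C@@H]2CC=C(C)[C@H]3O[C@@H]23)CC[C@H]1Br | intermediate
14 | (1R,6R)-6-[(2S,5R)-5-bromo-2,6,6-trimethyloxan-2-yl]-3-methylcyclohex-3-en-1-ol (C6'–OH trans to ring A) | CC1(C)O[C@](C)([C@@H]2CC=C(C)C[C@H]2O)CC[C@H]1Br | intermediate
15 | (6S)-6-[(2S,5R)-5-bromo-2,6,6-trimethyloxan-2-yl]-3-methylcyclohex-3-en-1-one | CC1(C)O[C@](C)([C@@H]2CC=C(C)CC2=O)CC[C@H]1Br | intermediate
16 | (1S,6R)-6-[(2S,5R)-5-bromo-2,6,6-trimethyloxan-2-yl]-3-methylcyclohex-3-en-1-ol (C6'–OH cis to ring A) | CC1(C)O[C@](C)([C@@H]2CC=C(C)C[C@@H]2O)CC[C@H]1Br | intermediate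
17 | tert-butyl{[(1S,6R)-6-[(2S,5R)-5-bromo-2,6,6-trimethyloxan-2-yl]-3-methylcyclohex-3-en-1-yl]oxy}dimethylsilane | CC1(C)O[C@](C)([C@@H]2CC=C(C)C[C@@H]2O[Si](C)(C)C(C)(C)C)CC[C@H]1Br | intermediate
18 | tert-butyl{[(1S,3S,4R,6R)-4-[(2S,5R)-5-bromo-2,6,6-trimethyloxan-2-yl]-1-methyl-7-oxabicyclo[4.1.0]heptan-3-yl]oxy}dimethylsilane (3',4'-oxirane on the upper face) | CC1(C)O[C@](C)([C@@H]2C[C@H]3O[C@@]3(C)C[C@@H]2O[Si](C)(C)C(C)(C)C)CC[C@H]1Br | intermediate
19 | (1R,2R,4S,5R)-2-bromo-5-[(2S,5R)-5-bromo-2,6,6-trimethyloxan-2-yl]-4-{[tert-butyl(dimethyl)silyl]oxy}-2-methylcyclohexan-1-ol (C4'–Br down, C3'–OH up) | CC1(C)O[C@](C)([C@@H]2C[C@@H](O)[C@](C)(Br)C[C@@H]2O[Si](C)(C)C(C)(C)C)CC[C@H]1Br | intermediate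
20 | C3' triflate, (1R,2R,4S,5R)-2-bromo-5-[(2S,5R)-5-bromo-2,6,6-trimethyloxan-2-yl]-4-{[tert-butyl(dimethyl)silyl]oxy}-2-methylcyclohexyl trifluoromethanesulfonate | CC1(C)O[C@](C)([C@@H]2C[C@@H](OS(=O)(=O)C(F)(F)F)[C@](C)(Br)C[C@@H]2O[Si](C)(C)C(C)(C)C)CC[C@H]1Br | intermediate
21 | tert-butyl{[(1S,2R,4S,5S)-4-bromo-2-[(2S,5R)-5-bromo-2,6,6-trimethyloxan-2-yl]-5-chloro-5-methylcyclohexyl]oxy}dimethylsilane | CC1(C)O[C@](C)([C@@H]2C[C@H](Br)[C@@](C)(Cl)C[C@@H]2O[Si](C)(C)C(C)(C)C)CC[C@H]1Br | intermediate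
22 | (1S,2R,4S,5S)-4-bromo-2-[(2S,5R)-5-bromo-2,6,6-trimethyloxan-2-yl]-5-chloro-5-methylcyclohexan-1-ol | CC1(C)O[C@](C)([C@@H]2C[C@H](Br)[C@@](C)(Cl)C[C@@H]2O)CC[C@H]1Br | target

Total step count: 15
Longest linear sequence: 15 steps (1 to 22; butenone 6 is bought)

Steps most likely to fail

Step 4. The enamine carbon C1' sits next to quaternary C6, so C–C bond formation may be slow or poorly face-selective, and the enamine or the aldehyde enolate may expel the β-oxygen O1 and open ring A. Fallback, auxiliary-controlled azaenolate alkylation: from 5, condensation with (R)-1-amino-2-(methoxymethyl)pyrrolidine gives the RAMP hydrazone F1. LiN(i-Pr)2 (THF, −78 °C) followed by 2-(2-iodoethyl)-2-methyl-1,3-dioxolane alkylates C1' on the face fixed by the chelated auxiliary and gives the alkylated hydrazone F2. Aqueous oxalic acid, then dilute HCl in THF, release the aldehyde and the ketone and so give keto aldehyde 7, where the route is rejoined; 7 is closed to 9 by the LiOH stage of step 4.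

Step 14. Chloride may open the bromonium ion at the secondary C3' (the trans-diaxial mode) instead of at C4', so that the bromine does not shift and the wrong constitutional isomer forms. Fallback, thermodynamic funnelling: the same operation from 19 then delivers the diaxial 3'-chloro-4'-bromo isomer F3, which is kept and heated in MeCN at 60–80 °C. This is the known thermal diaxial-to-diequatorial rearrangement of vicinal dihalides, in which the antiperiplanar C4' bromine re-forms the bromonium chloride ion pair and each halogen moves to the neighbouring carbon on its own face. Relief of the 1,3-diaxial contact between C4'–Br and the C6' silyloxy group, and the lack of an antiperiplanar bromine in the diequatorial product, should carry the material to 21, where the route is rejoined.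

Step 7. Zerovalent palladium may ionise the alkenyl oxirane of 12 or 13 in competition with the coupling, so that the oxirane is lost by allylic methylation or isomerisation. Fallback, open the oxirane before the coupling: from 10, SmI2 in THF/MeOH at −78 °C cleaves the α C–O bond and gives the trans ketol F4. TBSOTf and 2,6-lutidine give the silyl ether F5. KN(SiMe3)2 and PhNTf2 enolise away from the β-silyloxy group and give the enol triflate F6. MeZnCl with Pd(PPh3)4 gives the methyl alkene F7, and HF·pyridine removes the silyl group to give 14, where the route is rejoined.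

Further compounds
F1 | step 4 | RAMP hydrazone, (E)-2-[(2S,5R)-5-bromo-2,6,6-trimethyloxan-2-yl]-N-[(2R)-2-(methoxymethyl)pyrrolidin-1-yl]ethan-1-imine | CC1(C)O[C@](C)(C/C=N/N2CCC[C@@H]2COC)CC[C@H]1Br
F2 | step 4 | alkylated hydrazone, (E,2R)-2-[(2S,5R)-5-bromo-2,6,6-trimethyloxan-2-yl]-N-[(2R)-2-(methoxymethyl)pyrrolidin-1-yl]-4-(2-methyl-1,3-dioxolan-2-yl)butan-1-imine | CC1(C)O[C@](C)([C@@H](/C=N/N2CCC[C@@H]2COC)CCC3(C)OCCO3)CC[C@H]1Br
F3 | step 14 | diaxial isomer, tert-butyl{[(1S,2R,4R,5R)-5-bromo-2-[(2S,5R)-5-bromo-2,6,6-trimethyloxan-2-yl]-4-chloro-5-methylcyclohexyl]oxy}dimethylsilane | CC1(C)O[C@](C)([C@@H]2C[C@@H](Cl)[C@](C)(Br)C[C@@H]2O[Si](C)(C)C(C)(C)C)CC[C@H]1Br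
F4 | step 7 | trans ketol, (3R,4R)-4-[(2S,5R)-5-bromo-2,6,6-trimethyloxan-2-yl]-3-hydroxycyclohexan-1-one | CC1(C)O[C@](C)([C@@H]2CCC(=O)C[C@H]2O)CC[C@H]1Br
F5 | step 7 | silyl ether, (3R,4R)-4-[(2S,5R)-5-bromo-2,6,6-trimethyloxan-2-yl]-3-{[tert-butyl(dimethyl)silyl]oxy}cyclohexan-1-one | CC1(C)O[C@](C)([C@@H]2CCC(=O)C[C@H]2O[Si](C)(C)C(C)(C)C)CC[C@H]1Br
F6 | step 7 | enol triflate, (4R,5R)-4-[(2S,5R)-5-bromo-2,6,6-trimethyloxan-2-yl]-5-{[tert-butyl(dimethyl)silyl]oxy}cyclohex-1-en-1-yl trifluoromethanesulfonate | CC1(C)O[C@](C)([C@@H]2CC=C(OS(=O)(=O)C(F)(F)F)C[C@H]2O[Si](C)(C)C(C)(C)C)CC[C@H]1Br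
F7 | step 7 | methyl alkene, tert-butyl{[(1R,6R)-6-[(2S,5R)-5-bromo-2,6,6-trimethyloxan-2-yl]-3-methylcyclohex-3-en-1-yl]oxy}dimethylsilane | CC1(C)O[C@](C)([C@@H]2CC=C(C)C[C@H]2O[Si](C)(C)C(C)(C)C)CC[C@H]1Br
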